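(Its constants are those of an exercise; what happens was integrated by code.)

Start with partner.

    substrate → side product A (k1 = 4.9 × 10⁻⁴ /s)
    2 substrate → side product B (k2 = 0.12 /M/s)
    gas ⇌ partner, rate k3*(csat - [partner]) (k3 = 0.10 /s, csat = 4.3 mM)
    substrate + partner ⇌ target (K4 = 1400 /M, k4 = 0.37 /M/s)

| setting | delta | beta | zeta |
|---|---|---|---|
| substrate | 30 mM | 100 mM | 300 mM |
| gas | 4.3 mM (held) | 4.3 mM (held) | 4.3 mM (held) |
| time | 20 min | 20 min | 20 min |

- percent here means substrate units held: one side product B counts as two
- where a step has two of a species, its rate is k times that concentration squared, and two are used at each turn
- at the start none of partner is dissolved
- "hardly changes" means that all values lie within two and a half points (for a concentration: within two and a half percent of the largest)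
- run time (delta): 20 min

* [target] at the end for delta, beta, zeta, in this order
* the shape of the row from first to last (falls, then rises / falls all the way / hardly changes / rises, then falls / rises all the way)

Partner saturates at 4.3 mM, less than the delta charge of substrate, so write its balance. In delta, substrate at its charge uses partner at 0.0111 /s per unit of partner, slower than the transfer coefficient 0.10 /s, so partner stays near saturation. Substrate then sees a pseudo-first-order loss of 0.00208 /s, which matches the squared loss at 8.67 mM.

Carry one number, the balance ratio, target per substrate at equilibrium with saturated partner:

B = 6.02

Now take two extreme versions of delta, in fractions of the charge. The first has no back step, so the losses integrate directly: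

target, ceiling at the end of the run = 0.316

substrate, lowest = 0.0197

Their ratio is 16.0, more than B, so the back step must act, and what it returns feeds the other losses. Target therefore stays under the ceiling.

The second version is a low mark: target has caught up with balance on that lowest substrate, since with substrate small the forward and back steps together relax at a half-life of 6.23 min at saturated partner, shorter than the run of 20 min:

target, low mark = B × 0.0197 = 0.119

The back step keeps real substrate above that lowest value, so I expect delta between 0.119 and 0.316. The same ceiling in millimolar rises along the row, 9.47 mM, 16.2 mM, 23.1 mM, so I lean to a rising row.

The forecast gives 8 mM, 12.8 mM and 16 mM, shape rises all the way, resting on “about six target per substrate at saturation”. Its delta value is 0.267 of the charge, inside my range.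

The simulation gives 7.57 mM, 11.8 mM and 14.8 mM, shape rises all the way.

In delta the relaxation half-life of the target step at the end, 4.98 min, is shorter than the run of 20 min, and B times the substrate fraction read at the end, 4.20 %, gives 0.253 against a target reading of 25.2 %. In beta the same reading of target per substrate at the end is 6.90, above B.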